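**Plan** (unit A is the 6-linked isoflavone and unit B the 8-linked one; atoms are written C6(A), O7(B) and so on)
Cuts, in retrosynthetic order: the four aryl O–CH3 bonds; the two Si–O bonds of a temporary O5(A)–Si(t-Bu)2–O7(B) bridge; the biaryl bond C6(A)–C8(B); the bridge itself, leaving two differently masked copies of one isoflavone (biochanin A); then C2 and the aryl–acyl bond of that monomer, back to phloroglucinol, 4-methoxyphenylacetic acid and DMF.
Enabling feature: both axis carbons sit ortho to a phenolic oxygen of a phloroglucinol-type ring A. O5(A) has C6(A) as its only ortho C–H (its other ortho atom is the ring-fusion carbon C4a), and O7(B) is the only exocyclic oxygen next to C8(B). A one-atom bridge between these two oxygens therefore lets only C6(A) and C8(B) meet, in a seven-membered ring.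
Forward: the pyranone ring C is closed onto ring A in step 1. The monomer is then split into donor 5 (free 5-OH) and acceptor 9 (free 7-OH, iodine at C8). The two are tied through silicon (step 6), joined by intramolecular palladium-catalysed C–H arylation (step 7), unbridged (step 8) and demethylated (step 9).
Stereochemistry: the target has no stereocentre, and the tetra-ortho-oxygenated axis forms without control.

Key step: step 7

Assumption: the target SMILES carries no axial descriptor, so the hindered axis is made as the racemate.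

**Step 1**
Reactants: 1 phloroglucinol; 2 4-methoxyphenylacetic acid
Product: 4 biochanin A (5,7-dihydroxy-3-(4-methoxyphenyl)-4H-chromen-4-one), via deoxybenzoin 3 (not isolated)
Conditions: BF3·OEt2 (solvent), 85 °C; then DMF, MsCl, 50 to 90 °C; aq. NaOAc work-up
Reagents that add atoms: N,N-dimethylformamide (DMF), CN(C)C=O
Why: Friedel–Crafts acylation of the threefold-symmetric phloroglucinol can give only one ketone, and Vilsmeier-type C-formylation of its activated methylene followed by cyclodehydration onto either of two equivalent ortho hydroxyls closes the pyranone, which is the standard one-pot deoxybenzoin route to polyhydroxyisoflavones.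

**Step 2**
Reactants: 4 biochanin A
Product: 5 5-hydroxy-7-methoxy-3-(4-methoxyphenyl)-4H-chromen-4-one (donor monomer)
Conditions: MeI (1.1 equiv), K2CO3 (1.1 equiv), acetone, reflux
Reagents that add atoms: iodomethane (MeI), CI
Why: In this Williamson ether synthesis the acidic 7-OH is alkylated while the 5-OH, hydrogen-bonded to the C4 carbonyl, stays free under a mild carbonate base and about one equivalent of MeI.

**Step 3**
Reactants: 4 biochanin A
Product: 7 7-benzyloxy-5-methoxy-3-(4-methoxyphenyl)-4H-chromen-4-one, via 7-O-benzylbiochanin A 6 (not isolated)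
Conditions: BnBr (1.05 equiv), K2CO3, DMF, rt; then MeI (excess), more K2CO3, 50 °C
Reagents that add atoms: benzyl bromide (BnBr), BrCc1ccccc1; iodomethane (MeI), CI
Why: Two Williamson etherifications in sequence exploit the same acidity gap, since the 7-OH is benzylated at room temperature and the chelated 5-OH is methylated only with excess MeI on warming.

**Step 4**
Reactants: 7 7-benzyloxy-5-methoxy-3-(4-methoxyphenyl)-4H-chromen-4-one
Product: 8 7-hydroxy-5-methoxy-3-(4-methoxyphenyl)-4H-chromen-4-one
Conditions: H2 (1 atm), Pd/C (10 wt %), EtOAc–MeOH, rt, stopped after one equivalent of H2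
Reagents that add atoms: none
Why: Catalytic hydrogenolysis of the aryl benzyl ether is faster than reduction of the conjugated C2–C3 double bond at one atmosphere, so controlled uptake should free only the 7-OH.

**Step 5**
Reactants: 8 7-hydroxy-5-methoxy-3-(4-methoxyphenyl)-4H-chromen-4-one
Product: 9 7-hydroxy-8-iodo-5-methoxy-3-(4-methoxyphenyl)-4H-chromen-4-one (acceptor monomer)
Conditions: NIS (1.0 equiv), DMF, 0 °C to rt, dark
Reagents that add atoms: N-iodosuccinimide (NIS), O=C1CCC(=O)N1I
Why: Electrophilic aromatic iodination ortho to the free 7-OH should prefer C8 (para to the 5-OMe, flanked only by the OH and the ring oxygen O1) over the more crowded C6 between OH and OMe, in line with the known C8 halogenation of 5-O-alkylated 5,7-dioxygenated chromones.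

**Step 6**
Reactants: 5 donor monomer; 9 acceptor monomer
Product: 11 di-tert-butyl[(7-methoxy-3-(4-methoxyphenyl)-4-oxochromen-5-yl)oxy][(8-iodo-5-methoxy-3-(4-methoxyphenyl)-4-oxochromen-7-yl)oxy]silane, via silyl triflate 10 (not isolated)
Conditions: 5, t-Bu2Si(OTf)2 (1.05 equiv), 2,6-lutidine, CH2Cl2, 0 °C to rt; then 9, Et3N, DMAP (10 mol %), 40 °C
Reagents that add atoms: di-tert-butylsilyl bis(trifluoromethanesulfonate), CC(C)(C)[Si](OS(=O)(=O)C(F)(F)F)(OS(=O)(=O)C(F)(F)F)C(C)(C)C
Why: In this stepwise O-silylation the very electrophilic bis(triflate) silylates the sluggish chelated 5-OH once, the tert-butyl bulk keeps a second molecule of 5 out, and the remaining Si–OTf bond is then displaced by the more acidic 7-OH of 9 to give the unsymmetrical bis(aryloxy)silane.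

**Step 7**
Reactants: 11 silicon-bridged iodide
Product: 12 silylene-bridged 6(A),8(B)-biisoflavone, in which O5(A) and O7(B) are joined through Si(t-Bu)2 in a seven-membered 1,3,2-dioxasilepine and O7(A), O4'(A), O5(B) and O4'(B) are methyl ethers (racemic)
Conditions: Pd(OAc)2 (10 mol %), PCy3·HBF4 (20 mol %), PivOH (30 mol %), Ag2CO3 (1.0 equiv), 4 Å MS, DMA (0.02 M), 110 °C
Reagents that add atoms: none
Why: Zerovalent palladium inserts into the C8(B)–I bond, silver carbonate strips the iodide, and the pivalate-bound aryl palladium species cleaves the C6(A)–H bond by concerted metalation–deprotonation to give an eight-membered diaryl palladacycle, whose reductive elimination forms the C6(A)–C8(B) bond. The closest known reaction type is the palladium-catalysed intramolecular C–H arylation of di-tert-butylsilyl-bridged bis(aryloxy)silanes, which gives unsymmetrical 2,2'-biphenols after desilylation. The one new ring, the seven-membered dioxasilepine (C6(A), C5(A), O5(A), Si, O7(B), C7(B), C8(B)), closes by ring-contracting reductive elimination, and the geminal tert-butyl groups compress the O–Si–O angle and favour the folded conformer. No stereocentre is formed, and the new axis arises as a racemic pair of helically twisted bridged biaryls because nothing in the substrate is chiral. Site selectivity is needed on both rings: on the donor ring O5(A) has a single ortho C–H (C6; C4a is the ring fusion and C8 lies beyond the reach of the three-atom bridge), and on the acceptor ring the iodine marks C8(B) and not C6(B). The fourfold ortho congestion is eased because two ortho oxygens are tied back in the bridge and a third, O1(B), is part of the pyranone ring.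

**Step 8**
Reactants: 12 silylene-bridged biisoflavone
Product: 13 5(A),7(B)-dihydroxy-7(A),4'(A),5(B),4'(B)-tetramethoxy-6(A),8(B)-biisoflavone
Conditions: HF·pyridine, THF, 0 °C to rt (plastic vessel)
Reagents that add atoms: none
Why: Fluoride-driven cleavage of both aryl Si–O bonds is the standard removal of a di-tert-butylsilylene group, and it runs under mildly acidic conditions that spare the base-sensitive pyranone rings and the methyl ethers.

**Step 9**
Reactants: 13 tetramethyl ether
Product: 14 6,8''-bigenistein (target)
Conditions: BBr3 (16 equiv), CH2Cl2, −78 °C to rt (40 °C if needed); MeOH then water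
Reagents that add atoms: none
Why: Lewis acid mediated aryl methyl ether cleavage with BBr3 is the standard last step for flavonoid and biflavonoid methyl ethers, and it proceeds without opening the pyranone rings, so it should not scramble the 6,8-linkage.

**Compound list**
1 | phloroglucinol | Oc1cc(O)cc(O)c1 | starting material
2 | 4-methoxyphenylacetic acid | COc1ccc(CC(=O)O)cc1 | starting material
3 | 2-(4-methoxyphenyl)-1-(2,4,6-trihydroxyphenyl)ethanone (deoxybenzoin) | COc1ccc(CC(=O)c2c(O)cc(O)cc2O)cc1 | intermediate
4 | biochanin A | O=c1c(-c2ccc(OC)cc2)coc2cc(O)cc(O)c12 | intermediate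
5 | 5-hydroxy-7-methoxy-3-(4-methoxyphenyl)-4H-chromen-4-one | O=c1c(-c2ccc(OC)cc2)coc2cc(OC)cc(O)c12 | intermediate
6 | 7-O-benzylbiochanin A | O=c1c(-c2ccc(OC)cc2)coc2cc(OCc3ccccc3)cc(O)c12 | intermediate
7 | 7-benzyloxy-5-methoxy-3-(4-methoxyphenyl)-4H-chromen-4-one | O=c1c(-c2ccc(OC)cc2)coc2cc(OCc3ccccc3)cc(OC)c12 | intermediate
8 | 7-hydroxy-5-methoxy-3-(4-methoxyphenyl)-4H-chromen-4-one | O=c1c(-c2ccc(OC)cc2)coc2cc(O)cc(OC)c12 | intermediate
9 | 7-hydroxy-8-iodo-5-methoxy-3-(4-methoxyphenyl)-4H-chromen-4-one | O=c1c(-c2ccc(OC)cc2)coc2c(I)c(O)cc(OC)c12 | intermediate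
10 | di-tert-butyl[(7-methoxy-3-(4-methoxyphenyl)-4-oxochromen-5-yl)oxy]silyl triflate | O=c1c(-c2ccc(OC)cc2)coc2cc(OC)cc(O[Si](C(C)(C)C)(C(C)(C)C)OS(=O)(=O)C(F)(F)F)c12 | intermediate
11 | unsymmetrical O5(A)–Si(t-Bu)2–O7(B) bis(aryloxy)silane with iodine at C8(B) | O=c1c(-c2ccc(OC)cc2)coc2cc(OC)cc(O[Si](C(C)(C)C)(C(C)(C)C)Oc3cc(OC)c4c(=O)c(-c5ccc(OC)cc5)coc4c3I)c12 | intermediate
12 | silylene-bridged 6(A),8(B)-biisoflavone tetramethyl ether (1,3,2-dioxasilepine, racemic) | O=c1c(-c2ccc(OC)cc2)coc2cc(OC)c3c(c12)O[Si](C(C)(C)C)(C(C)(C)C)Oc1cc(OC)c2c(=O)c(-c4ccc(OC)cc4)coc2c1-3 | intermediate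
13 | 5(A),7(B)-dihydroxy-7(A),4'(A),5(B),4'(B)-tetramethoxy-6(A),8(B)-biisoflavone | O=c1c(-c2ccc(OC)cc2)coc2cc(OC)c(-c3c(O)cc(OC)c4c(=O)c(-c5ccc(OC)cc5)coc34)c(O)c12 | intermediate
14 | 6,8''-bigenistein | O=c1c(-c2ccc(O)cc2)coc2cc(O)c(-c3c(O)cc(O)c4c(=O)c(-c5ccc(O)cc5)coc34)c(O)c12 | target

**Totals**
Total step count: 9.
Longest linear sequence: 8 steps (1, 3, 4, 5, 6, 7, 8, 9).

**Steps most likely to fail**

Step 7. Palladation of the doubly flanked C6(A)–H bond may be slow. Protodeiodination, palladation of a tert-butyl methyl group, or cleavage of the aryl silyl ether bridge by pivalate could then overtake ring closure.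
The fallback is an intermolecular Suzuki–Miyaura union without any bridge. It sets out from 5 and 9 and comes back at 14.
- Phenol 9 is O-methylated (MeI, K2CO3, DMF) to 8-iodo-5,7,4'-trimethoxyisoflavone F1.
- Miyaura borylation (B2pin2, Pd(dppf)Cl2, KOAc, dioxane, 90 °C) converts this into 5,7,4'-trimethoxyisoflavone-8-boronic acid pinacol ester F2.
- Separately, 5 is iodinated under the direction of its free 5-OH (NIS, DMF) to 5-hydroxy-6-iodo-7,4'-dimethoxyisoflavone F3.
- The two are joined (Pd2(dba)3, SPhos, K3PO4, toluene–water, 100 °C) to the 5(A)-hydroxy pentamethyl ether of the 6,8-dimer F4.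
- BBr3 as in step 9 then leads to 14.

Step 6. Silylation of the chelated, peri-hindered 5-OH may be sluggish, and aryloxy groups may scramble on silicon towards symmetric silanes.
The fallback is a carbon bridge built by O-alkylation in place of O-silylation. It sets out from 5 (with 9 as partner) and comes back at 14.
- Compound 5 with NaH and ClCH2SMe in DMF should give the 5-O-(methylthiomethyl) ether F5.
- SO2Cl2 in CH2Cl2 converts this into the 5-O-chloromethyl ether F6.
- Alkylation of 9 with it (K2CO3, DMF) gives the formaldehyde-acetal-bridged iodide F7.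
- The conditions of step 7 close the seven-membered 1,3-dioxepine F8.
- BBr3 cleaves the acetal and the four methyl ethers in one operation to reach 14.

Step 5. Site selectivity between C8 and C6 may be poor, and over-iodination of the free phenol is possible.
The fallback moves the iodination one stage earlier, onto the 5,7-dialkoxy pattern whose C8 preference is established, and replaces hydrogenolysis by acidolysis. It sets out from 7 and comes back at 9.
- Compound 7 with NIS and catalytic TFA in MeCN should give 7-benzyloxy-8-iodo-5,4'-dimethoxyisoflavone F9.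
- Debenzylation with TFA and pentamethylbenzene at rt, which leaves the C–I bond alone, then gives 9.

**Further compounds**
F1 | step 7 | 8-iodo-5,7,4'-trimethoxyisoflavone | O=c1c(-c2ccc(OC)cc2)coc2c(I)c(OC)cc(OC)c12
F2 | step 7 | 5,7,4'-trimethoxyisoflavone-8-boronic acid pinacol ester | O=c1c(-c2ccc(OC)cc2)coc2c(B3OC(C)(C)C(C)(C)O3)c(OC)cc(OC)c12
F3 | step 7 | 5-hydroxy-6-iodo-7,4'-dimethoxyisoflavone | O=c1c(-c2ccc(OC)cc2)coc2cc(OC)c(I)c(O)c12
F4 | step 7 | 5(A)-hydroxy pentamethyl ether of the 6,8-dimer | O=c1c(-c2ccc(OC)cc2)coc2cc(OC)c(-c3c(OC)cc(OC)c4c(=O)c(-c5ccc(OC)cc5)coc34)c(O)c12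
F5 | step 6 | 5-O-(methylthiomethyl) ether of 5 | O=c1c(-c2ccc(OC)cc2)coc2cc(OC)cc(OCSC)c12
F6 | step 6 | 5-O-chloromethyl ether of 5 | O=c1c(-c2ccc(OC)cc2)coc2cc(OC)cc(OCCl)c12
F7 | step 6 | formaldehyde-acetal-bridged iodide | O=c1c(-c2ccc(OC)cc2)coc2cc(OC)cc(OCOc3cc(OC)c4c(=O)c(-c5ccc(OC)cc5)coc4c3I)c12
F8 | step 6 | methylene-bridged 6,8-dimer (1,3-dioxepine) | O=c1c(-c2ccc(OC)cc2)coc2cc(OC)c3c(c12)OCOc1cc(OC)c2c(=O)c(-c4ccc(OC)cc4)coc2c1-3
F9 | step 5 | 7-benzyloxy-8-iodo-5,4'-dimethoxyisoflavone | O=c1c(-c2ccc(OC)cc2)coc2c(I)c(OCc3ccccc3)cc(OC)c12
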